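The decision is to judge these flasks by counting incoming ligand against starting complex, and to take rates second.

| setting | gamma | theta | larch | cedar | ash | alder |
|---|---|---|---|---|---|---|
| starting complex | 0.16 M | 0.16 M | 0.040 M | 0.040 M | 0.16 M | 0.16 M |
| incoming ligand | 0.112 M | 0.112 M | 0.250 M | 0.112 M | 0.250 M | 0.112 M |
| leaving ligand | 0.54 M (in portions, 3) | 1.6 M (in portions, 3) | 0.800 M (in portions, 3) | 0.800 M (in portions, 3) | 0.800 M (in portions, 3) | 0.800 M (in portions, 3) |
| temperature | 50 °C | 50 °C | 50 °C | 50 °C | 50 °C | 50 °C |
| remark | run made earlier; portions every 30 s | run made earlier; portions every 30 s | the portions of leaving ligand follow each other after 30 s, the first at the start | the portions of leaving ligand follow each other after 30 s, the first at the start | the portions of leaving ligand follow each other after 30 s, the first at the start | the portions of leaving ligand follow each other after 30 s, the first at the start |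
| time |  |  | 40 min | 40 min | 40 min | 40 min |

| run | time / min | complex with two exchanged / % | starting complex / % |
|---|---|---|---|
| gamma | 0.667 | 0 | 93.0 |
| gamma | 1.33 | 0 | 87.4 |
| gamma | 3.00 | 3.4 | 77.5 |
| gamma | 8.00 | 10.1 | 59.6 |
| theta | 0.667 | 0.4 | 93.7 |
| theta | 1.33 | 0.9 | 89.1 |
| theta | 3.00 | 3.7 | 75.3 |
| theta | 8.00 | 9.2 | 62.6 |

(each reading ± 1 percentage point)

* all flasks from highest to lowest amount of complex with two exchanged, in percent of the starting complex charged, at 40 min (larch / cedar / ash / alder)
* the amount of complex with two exchanged, in percent of the starting complex charged of the flask you put first, at 40 min
* the amount of complex with two exchanged, in percent of the starting complex charged of the flask you put last, at 40 min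

- no earlier run changes the charge of incoming ligand; that part of a forecast is a guess

Leaving ligand comes first. By hand, more of it might hold back an exchange that releases it. Theta carries 2.96 times gamma's charge. Yet starting complex reads 75.3% in theta against 77.5% in gamma at 3.00 min, and 62.6% against 59.6% at 8.00 min. The difference changes sign, so these runs show no steady effect on the loss of starting complex.

Incoming ligand comes next, and no earlier run varies its charge, so its order is a guess. Still, gamma's fractional loss of starting complex reads 0.109 /min at first and 0.0525 /min later, about half. Plain first order in starting complex would hold it steady. That fall is what a rate tied to a falling amount of incoming ligand would show, and the tie stays a guess.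

Starting complex comes last. Cedar has a quarter of alder's charge with the same incoming ligand, so each starting complex has more incoming ligand to draw on. Alder holds 0.700 incoming ligand per starting complex charged; this ratio is the exchange budget. Each exchange is taken to use one incoming ligand, so a full double exchange needs a budget of two:

complex with two exchanged ≤ budget / 2
larch 6.25, cedar 2.80, ash 1.56
ceiling: ash 78.0%, alder 35.0%

In ash and alder incoming ligand is the limiting reagent. Larch and cedar both exceed two, so the budget does not separate them. The ceiling is no yield: gamma at 8.00 min has 30 percentage points of its complex in forms not read. The commitment is ash third and alder last, with the top two left open.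

The forecast gives larch > cedar > ash > alder, with 99% (from 92% to 100%) for the first flask and 17% (from 14% to 21%) for the last, saying “Alder has too little incoming ligand and stalls at about 17%”.

The flasks give cedar > larch > ash > alder: cedar 30.1%, larch 25.7%, ash 15.8%, alder 4.86%.

    leaving ligand + complex with two exchanged → side product (k = 8.70 × 10⁻⁴ /M/s, Ea = 58.0 kJ/mol)
    complex with one exchanged + incoming ligand → leaving ligand + complex with two exchanged (k = 0.0220 /M/s, Ea = 46.0 kJ/mol)
    starting complex + incoming ligand → leaving ligand + complex with one exchanged (k = 0.0160 /M/s, Ea = 51.0 kJ/mol)
    (constants at 50 °C)

In alder at 40.0 min, 0.290% of the incoming ligand charge is left. Complex with one exchanged at 30.5%, complex with two exchanged at 4.86% and side product at 14.8%, which carries both exchanges, count to 0.698 exchanges per starting complex charged, against a budget of 0.700. The neighbouring flask is alder with 0.19 M of incoming ligand, so its budget is 1.19. There 0.941% of the incoming ligand charge is left, and the same count gives 1.18. Its side product stands at 34.1% and its complex with two exchanged at 10.7%.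

All runs stem from a simulated flask from invented constants; the scatter is artificial.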